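The C13–C14 bond at the spiro centre is made by a tethered radical conjugate addition. A bromoacetal hung on the C20 oxygen (later the acetate oxygen) generates a C14 radical that adds to C13 of a spiro-3(2H)-furanone built on C9. The step exploits the gauche 1,3-relationship between C20 on C10 and the ring-C oxygen on C9 (rings B and C): it closes a temporary eight-membered acetal ring, sets quaternary C13 from the C10 face and installs C14/C15. Acetal hydrolysis, reduction and lactonisation then give ring D; the C11 carbonyl that activates C13 is removed afterwards. The cis-decalin comes from a Michael–alkylation annulation.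

Key step: step 11

Remark on numbering: labdane numbering is used. Ring A = C1–C5, C10; ring B = C5–C10; ring C = tetrahydrofuran (O, C9, C11, C12, C13); ring D = spiro γ-lactone (C13, C14, C15, O, C16); ring E = 19,6-lactone. C17 = methyl on C8, C18 = methyl on C4, C19 = carboxyl carbon on C4, C20 = carbon on C10. β = the face of C20.

Remark on the chemistry: the structure as written has H5 on the same face as C20, C19 and O6 (rings A/B cis-fused), and the route is planned for exactly this series. Compound 1 is taken as a commercial enantiopure building block.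

Step 1
Reactants: 1 (R)-4-[(tert-butyldimethylsilyl)oxy]cyclohex-2-en-1-one
Product: 2 trans-6-methyl enone
Conditions: LiN(iPr)2, THF, −78 °C; MeI, −78 → −40 °C
Reagents that add atoms: iodomethane, CI
Why: Kinetic α′-enolate alkylation, in which MeI should approach the cross-conjugated lithium enolate anti to the pseudo-axial 4-OTBS group, so that the future C8 methyl is set trans to the silyl ether.

Step 2
Reactants: 2 trans-6-methyl enone
Product: 3 2-iodo enone
Conditions: I2, pyridine, CH2Cl2, 0 → 25 °C
Reagents that add atoms: iodine, II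
Why: α-Iodination of the enone by conjugate addition of pyridine, iodination of the enolate and elimination (Baylis–Hillman-type sequence); no stereocentre is touched.

Step 3
Reactants: 3 2-iodo enone
Product: 4 enone ester
Conditions: CO (1 atm), MeOH, PdCl2(PPh3)2 (cat.), Et3N, DMF, 50 °C
Reagents that add atoms: carbon monoxide, [C-]#[O+]; methanol, CO
Why: Palladium-catalysed alkoxycarbonylation of the alkenyl iodide (oxidative addition, CO insertion, methanolysis) should give the doubly activated alkene needed for the annulation.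

Step 4
Reactants: 4 enone ester; 5 tert-butyl 5-bromopentanoate
Product: 7 cis-decalin keto diester, via Michael adduct enolate 6 (not isolated)
Conditions: 5, LiN(iPr)2, THF, −78 °C; then 4, −78 °C; then DMPU, −78 → 25 °C
Reagents that add atoms: none
Why: Michael-initiated ring closure: the ester enolate should add to C5 anti to the adjacent 6-OTBS group, and the resulting β-keto ester enolate is C-alkylated (6-exo-tet) on the face that carries the chain, which sets C5 and C10 (cis-fused; H5, CO2Me and OTBS all β) while C4 stays epimerisable.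

Step 5
Reactants: 7 cis-decalin keto diester; 8 ethynyl(trimethyl)silane
Product: 9 C9 propargylic alcohol
Conditions: 8, n-butyllithium, THF, −78 °C; CeCl3, −78 °C; then 7; aq. NH4Cl
Reagents that add atoms: none
Why: 1,2-Addition of the weakly basic cerium acetylide to the hindered ketone should occur from the β-face, because the α-face is flanked by both the C8 methyl and C1 of ring A; this sets C9 (O α, alkynyl β).

Step 6
Reactants: 9 C9 propargylic alcohol
Product: 10 C20,C9 diol
Conditions: LiBH4, THF, MeOH (cat.), 0 → 40 °C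
Reagents that add atoms: none
Why: Hydride reduction of the methyl ester, assisted by the neighbouring C9 hydroxyl, should leave the hindered tert-butyl ester intact; removing the C20 carbonyl also rules out retro-aldol cleavage in the next step.

Step 7
Reactants: 10 C20,C9 diol
Product: 12 methylated alkyne diol, via silyl alkyne diol 11 (not isolated)
Conditions: LiN(iPr)2 (3.3 equiv), THF, −78 → −30 °C; MeI (1.1 equiv); then MeOH, K2CO3, 25 °C
Reagents that add atoms: iodomethane, CI
Why: Ester enolate alkylation of the trianion: allylic 1,3-strain keeps C6 axial on ring A and the lithium-bridged C9/C20 alkoxides keep C20 axial over the β-face of C4, so MeI should enter equatorially from the α-face (C18 α, C19 β), and methanolic carbonate then cleaves the alkynyl C–Si bond.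

Step 8
Reactants: 12 methylated alkyne diol; 13 ethyl vinyl ether
Product: 14 C20 bromoacetal
Conditions: NBS, 13 (excess), CH2Cl2, −40 → 0 °C
Reagents that add atoms: N-bromosuccinimide, O=C1CCC(=O)N1Br
Why: Bromoacetalisation: NBS activates the vinyl ether and the primary C20–OH traps the bromo-oxocarbenium ion, the tertiary C9–OH being too hindered; the acetal carbon (future C15) forms as two epimers, which does not matter.

Step 9
Reactants: 14 C20 bromoacetal; 15 methyl chlorooxoacetate
Product: 16 ynone ester
Conditions: CuI (cat.), Et3N, THF, 25 °C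
Reagents that add atoms: none
Why: Copper-catalysed acylation of the terminal alkyne by the acid chloride through a copper acetylide (alkynyl ketone synthesis) should give the 2-oxo-3-ynoate without strong base.

Step 10
Reactants: 16 ynone ester
Product: 18 spiro-furanone, via enaminone 17 (not isolated)
Conditions: Et2NH, THF, 0 °C; then AcOH–NaOAc, H2O, 25 °C
Reagents that add atoms: water, O
Why: Conjugate addition of the amine to the ynone, hydrolysis of the enaminone and cyclodehydration of the C9 hydroxyl onto the C13 ketone isomerise the γ-hydroxy ynone to the 3(2H)-furanone, which forms ring C and makes C13 an electrophilic sp2 carbon.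

Step 11
Reactants: 18 spiro-furanone
Product: 19 cyclic acetal keto ester
Conditions: Bu3SnH, AIBN (slow addition), benzene (0.005 M), 80 °C
Reagents that add atoms: none
Why: Proposed new method: bromine abstraction from the C20-anchored bromoacetal gives a nucleophilic primary radical at C14 that adds to C13, the β-carbon of the 3(2H)-furanone that also carries the C16 ester, and the resulting C12 radical next to the C11 ketone is reduced by Bu3SnH; the closest known reactions are the Ueno–Stork bromoacetal cyclisation and radical additions to β-alkoxy enoates, which normally close five- or six-membered rings. The ring closed is the eight-membered acetal ring C13–C14–C15–O–C20–C10–C9–O (8-exo-trig), but C9–C10 and O–C13 are held by ring B and the furanone, so only three single bonds must be frozen, as in a 5-exo closure. C13 is the only lasting new stereocentre: the tether can reach it only across the furanone face that looks toward C10 (in the ring-B chair with O9 and C20 both equatorial), so C14 should end on the C10 side and the ester carbon C16 on the C8 side, as the target requires. The step needs attack at C13 and not at C12, which ring size and the ketone-stabilised product radical secure, and cyclisation faster than direct reduction, which high dilution and slow addition of the hydride serve. The acetal carbon C15 is carried as epimers and is erased in step 12.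

Step 12
Reactants: 19 cyclic acetal keto ester
Product: 22 diol spirolactone, via aldehyde 20 (not isolated), via triol ester 21 (not isolated)
Conditions: PPTS, acetone–H2O, 40 °C; then NaBH4, MeOH, 0 °C
Reagents that add atoms: water, O
Why: Mild acid hydrolysis of the mixed acetal frees C20–OH and unmasks C15 as an aldehyde; borohydride reduces this aldehyde and the C11 ketone, and the C15 alkoxide should close ring D on the C16 methyl ester (γ-lactonisation).

Step 13
Reactants: 22 diol spirolactone
Product: 23 C20 acetate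
Conditions: AcCl, 2,4,6-collidine, CH2Cl2, −78 °C
Reagents that add atoms: acetyl chloride, CC(=O)Cl
Why: Selective acylation of the primary C20–OH at low temperature; the secondary C11–OH next to the spiro centre C9 should react far more slowly.

Step 14
Reactants: 23 C20 acetate
Product: 24 C11 thiocarbonylimidazolide
Conditions: 1,1′-thiocarbonyldiimidazole, DMAP, ClCH2CH2Cl, 70 °C
Reagents that add atoms: 1,1′-thiocarbonyldiimidazole, S=C(n1ccnc1)n1ccnc1
Why: Thioacylation of the C11–OH gives the thiocarbonyl derivative needed for radical deoxygenation.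

Step 15
Reactants: 24 C11 thiocarbonylimidazolide
Product: 25 11-deoxy spirolactone
Conditions: Bu3SnH, AIBN, toluene, 100 °C
Reagents that add atoms: none
Why: Barton–McCombie deoxygenation: the stannyl radical adds to sulfur, the C11–O bond fragments and the secondary radical is reduced, which removes the oxygen that served to activate C13.

Step 16
Reactants: 25 11-deoxy spirolactone
Product: 27 target, via hydroxy acid 26 (not isolated)
Conditions: TFA, CH2Cl2, H2O (trace), 0 → 25 °C; evaporate; then EDC·HCl, DMAP, CH2Cl2 (high dilution), 25 °C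
Reagents that add atoms: none
Why: Acidolysis removes the tert-butyl ester and the silyl ether, and carbodiimide activation should close the γ-lactone (ring E) between the 4β-carboxyl and the 6β-hydroxyl, the only free hydroxyl left; all stereocentres are already in place.

Compound list

1 | (R)-4-[(tert-butyldimethylsilyl)oxy]cyclohex-2-en-1-one | C1=C[C@H](O[Si](C)(C)C(C)(C)C)CCC1=O | starting material
2 | (4R,6R)-4-[(tert-butyldimethylsilyl)oxy]-6-methylcyclohex-2-en-1-one (4,6-trans) | C1=C[C@H](O[Si](C)(C)C(C)(C)C)C[C@@H](C)C1=O | intermediate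
3 | (4R,6R)-4-[(tert-butyldimethylsilyl)oxy]-2-iodo-6-methylcyclohex-2-en-1-one | IC1=C[C@H](O[Si](C)(C)C(C)(C)C)C[C@@H](C)C1=O | intermediate
4 | methyl (3R,5R)-3-[(tert-butyldimethylsilyl)oxy]-5-methyl-6-oxocyclohex-1-ene-1-carboxylate | COC(=O)C1=C[C@H](O[Si](C)(C)C(C)(C)C)C[C@@H](C)C1=O | intermediate
5 | tert-butyl 5-bromopentanoate | CC(C)(C)OC(=O)CCCCBr | starting material
6 | Michael adduct (lithium enolate in the flask, drawn as the β-keto ester): ring B with 6β-OTBS, 8α-Me, 9-oxo, 10-CO2Me and, at C5 on the α-face, the CH(CO2tBu)CH2CH2CH2Br chain; C4 and C10 not yet fixed | COC(=O)C1[C@@H](C(CCCBr)C(=O)OC(C)(C)C)[C@H](O[Si](C)(C)C(C)(C)C)C[C@@H](C)C1=O | intermediate (not isolated)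
7 | cis-decalin keto diester: 10β-CO2Me, 5β-H, 6β-OTBS, 8α-Me, 9-oxo, 4-CO2tBu (both C4 epimers) | COC(=O)[C@]12CCCC(C(=O)OC(C)(C)C)[C@H]1[C@H](O[Si](C)(C)C(C)(C)C)C[C@@H](C)C2=O | intermediate
8 | ethynyl(trimethyl)silane | C#C[Si](C)(C)C | starting material
9 | C9 propargylic alcohol: 9α-OH, 9β-(trimethylsilyl)ethynyl, otherwise as 7 (C4 epimers) | COC(=O)[C@]12CCCC(C(=O)OC(C)(C)C)[C@H]1[C@H](O[Si](C)(C)C(C)(C)C)C[C@@H](C)[C@]2(O)C#C[Si](C)(C)C | intermediate
10 | C20,C9 diol: C20 = CH2OH, 9α-OH, 4-CO2tBu (C4 epimers), silyl alkyne | OC[C@]12CCCC(C(=O)OC(C)(C)C)[C@H]1[C@H](O[Si](C)(C)C(C)(C)C)C[C@@H](C)[C@]2(O)C#C[Si](C)(C)C | intermediate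
11 | silyl alkyne diol with 4α-methyl and 4β-CO2tBu | OC[C@]12CCC[C@](C)(C(=O)OC(C)(C)C)[C@H]1[C@H](O[Si](C)(C)C(C)(C)C)C[C@@H](C)[C@]2(O)C#C[Si](C)(C)C | intermediate (not isolated)
12 | methylated alkyne diol: 4α-Me, 4β-CO2tBu, C20 = CH2OH, 9α-OH, 9β-ethynyl, 6β-OTBS, 8α-Me, 5β-H | OC[C@]12CCC[C@](C)(C(=O)OC(C)(C)C)[C@H]1[C@H](O[Si](C)(C)C(C)(C)C)C[C@@H](C)[C@]2(O)C#C | intermediate
13 | ethyl vinyl ether (ethoxyethene) | C=COCC | starting material
14 | C20 bromoacetal: C20–O–CH(OEt)–CH2Br (acetal epimers), otherwise as 12 | CCOC(CBr)OC[C@]12CCC[C@](C)(C(=O)OC(C)(C)C)[C@H]1[C@H](O[Si](C)(C)C(C)(C)C)C[C@@H](C)[C@]2(O)C#C | intermediate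
15 | methyl chlorooxoacetate | COC(=O)C(=O)Cl | starting material
16 | ynone ester: C9β–C≡C–C(=O)–CO2Me, otherwise as 14 | CCOC(CBr)OC[C@]12CCC[C@](C)(C(=O)OC(C)(C)C)[C@H]1[C@H](O[Si](C)(C)C(C)(C)C)C[C@@H](C)[C@]2(O)C#CC(=O)C(=O)OC | intermediate
17 | enaminone: C9–C(NEt2)=CH–C(=O)–CO2Me | CCOC(CBr)OC[C@]12CCC[C@](C)(C(=O)OC(C)(C)C)[C@H]1[C@H](O[Si](C)(C)C(C)(C)C)C[C@@H](C)[C@]2(O)C(N(CC)CC)=CC(=O)C(=O)OC | intermediate (not isolated)
18 | spiro-furanone: ring C = O(9α)–C9–C11(=O)–C12H=C13(CO2Me); C20 bromoacetal retained | CCOC(CBr)OC[C@]12CCC[C@](C)(C(=O)OC(C)(C)C)[C@H]1[C@H](O[Si](C)(C)C(C)(C)C)C[C@@H](C)[C@]24C(=O)C=C(C(=O)OC)O4 | intermediate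
19 | cyclic acetal keto ester: new C13–C14 bond; eight-membered ring C13–C14–C15H(OEt)–O–C20–C10–C9–O; C11 ketone; C13 carries CO2Me, C14 on the C10 side | CCOC5OC[C@]12CCC[C@](C)(C(=O)OC(C)(C)C)[C@H]1[C@H](O[Si](C)(C)C(C)(C)C)C[C@@H](C)[C@]24C(=O)C[C@@](C5)(C(=O)OC)O4 | intermediate
20 | aldehyde: C13–CH2–CHO (C15), C20–OH, C11 ketone, C16 methyl ester | OC[C@]12CCC[C@](C)(C(=O)OC(C)(C)C)[C@H]1[C@H](O[Si](C)(C)C(C)(C)C)C[C@@H](C)[C@]24C(=O)C[C@@](CC=O)(C(=O)OC)O4 | intermediate (not isolated)
21 | triol ester: C15–OH, C11–OH, C20–OH, C16 methyl ester | OC[C@]12CCC[C@](C)(C(=O)OC(C)(C)C)[C@H]1[C@H](O[Si](C)(C)C(C)(C)C)C[C@@H](C)[C@]24C(O)C[C@@](CCO)(C(=O)OC)O4 | intermediate (not isolated)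
22 | diol spirolactone: ring D closed (16,15-olide, 13S), C11–OH (epimers), C20–OH | OC[C@]12CCC[C@](C)(C(=O)OC(C)(C)C)[C@H]1[C@H](O[Si](C)(C)C(C)(C)C)C[C@@H](C)[C@]24C(O)C[C@]1(CCOC1=O)O4 | intermediate
23 | C20 acetate of 22 | CC(=O)OC[C@]12CCC[C@](C)(C(=O)OC(C)(C)C)[C@H]1[C@H](O[Si](C)(C)C(C)(C)C)C[C@@H](C)[C@]24C(O)C[C@]1(CCOC1=O)O4 | intermediate
24 | C11 O-(imidazol-1-ylthiocarbonyl) derivative of 23 | CC(=O)OC[C@]12CCC[C@](C)(C(=O)OC(C)(C)C)[C@H]1[C@H](O[Si](C)(C)C(C)(C)C)C[C@@H](C)[C@]24C(OC(=S)n5ccnc5)C[C@]1(CCOC1=O)O4 | intermediate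
25 | 11-deoxy spirolactone: 20-OAc, 6β-OTBS, 19-tert-butyl ester, rings C and D complete | CC(=O)OC[C@]12CCC[C@](C)(C(=O)OC(C)(C)C)[C@H]1[C@H](O[Si](C)(C)C(C)(C)C)C[C@@H](C)[C@]24CC[C@]1(CCOC1=O)O4 | intermediate
26 | hydroxy acid: 6β-OH, 4β-CO2H | CC(=O)OC[C@]12CCC[C@](C)(C(=O)O)[C@H]1[C@H](O)C[C@@H](C)[C@]24CC[C@]1(CCOC1=O)O4 | intermediate (not isolated)
27 | (13R)-20-acetoxy-9α,13-epoxy-5β-labdane-19,6β:16,15-diolide | CC(=O)OC[C@@]12CCC[C@]3(C)C(=O)O[C@H](C[C@@H](C)[C@]14CC[C@]1(CCOC1=O)O4)[C@@H]23 | target

Total step count: 16. Longest linear sequence: 16 steps (from 1).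

Steps most likely to fail

Step 11 (the proposed method). The C14 radical may be reduced by the tin hydride before it reaches C13, or the ring-B chair that brings C20 next to C13 may be too sparsely populated. The fallback uses ordinary tin hydride 5-exo-trig cyclisation of a bromoalkyl ester onto an activated alkene; it sets out from 12 and comes back at 23. Compound 12 is acetylated at C20 (AcCl, collidine) to the 20-acetate alkyne F1. 2-Bromoethanol and oxalyl chloride give 2-bromoethyl chlorooxoacetate F2. CuI/Et3N coupling of F1 and F2 gives the ynone 2-bromoethyl ester F3, and Et2NH followed by buffered aqueous acid gives the furanone 2-bromoethyl ester F4. Bu3SnH/AIBN then closes ring D directly through the same C13–C14 bond and should give the spirolactone ketone F5. Here no tether selects the face, so the C13 epimers would have to be separated. NaBH4 reduction of the C11 ketone gives 23.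

Step 7. MeI may attack the β-face of the C4 enolate if the trianion does not hold the chair in which C20 shields that face. The fallback locks this chair with a temporary ring; it sets out from 10 and comes back at 12. 2-Methoxypropene and PPTS convert the C9/C20 diol into the C9,C20-acetonide F6, a 1,3-dioxane that can only exist when C20 and the C9 oxygen are gauche, that is with C20 axial on ring A. LiN(iPr)2/MeI then gives the methylated acetonide F7, and PPTS/MeOH followed by K2CO3/MeOH removes the acetonide and the alkynyl silyl group to give 12.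

Step 16. Closure of ring E may be slow because ring A must leave its chair to bring C19 to O6, so N-acylurea formation or intermolecular esterification may take over. The fallback forms the same C–O bond by carboxylate alkylation with inversion; it sets out from 25 and comes back at 27. HF·pyridine gives the 6β-alcohol F8, Dess–Martin periodinane the 6-ketone F9, and LiBH(s-Bu)3 at −78 °C (equatorial attack) the axial 6α-alcohol F10. TFA gives the 6α-hydroxy acid F11, and PPh3/DIAD (Mitsunobu lactonisation, inversion at C6) gives 27.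

Further compounds

F1 | step 11 | 20-acetate alkyne (C20 acetate of 12) | CC(=O)OC[C@]12CCC[C@](C)(C(=O)OC(C)(C)C)[C@H]1[C@H](O[Si](C)(C)C(C)(C)C)C[C@@H](C)[C@]2(O)C#C
F2 | step 11 | 2-bromoethyl chlorooxoacetate | O=C(Cl)C(=O)OCCBr
F3 | step 11 | ynone 2-bromoethyl ester | CC(=O)OC[C@]12CCC[C@](C)(C(=O)OC(C)(C)C)[C@H]1[C@H](O[Si](C)(C)C(C)(C)C)C[C@@H](C)[C@]2(O)C#CC(=O)C(=O)OCCBr
F4 | step 11 | furanone 2-bromoethyl ester | CC(=O)OC[C@]12CCC[C@](C)(C(=O)OC(C)(C)C)[C@H]1[C@H](O[Si](C)(C)C(C)(C)C)C[C@@H](C)[C@]24C(=O)C=C(C(=O)OCCBr)O4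
F5 | step 11 | spirolactone ketone (C11 ketone, 20-OAc) | CC(=O)OC[C@]12CCC[C@](C)(C(=O)OC(C)(C)C)[C@H]1[C@H](O[Si](C)(C)C(C)(C)C)C[C@@H](C)[C@]24C(=O)C[C@]1(CCOC1=O)O4
F6 | step 7 | C9,C20-acetonide of 10 (C4 epimers) | CC1(C)OC[C@]23CCCC(C(=O)OC(C)(C)C)[C@H]2[C@H](O[Si](C)(C)C(C)(C)C)C[C@@H](C)[C@]3(O1)C#C[Si](C)(C)C
F7 | step 7 | methylated acetonide (4α-Me, 4β-CO2tBu) | CC1(C)OC[C@]23CCC[C@](C)(C(=O)OC(C)(C)C)[C@H]2[C@H](O[Si](C)(C)C(C)(C)C)C[C@@H](C)[C@]3(O1)C#C[Si](C)(C)C
F8 | step 16 | 6β-alcohol (tert-butyl ester kept) | CC(=O)OC[C@]12CCC[C@](C)(C(=O)OC(C)(C)C)[C@H]1[C@H](O)C[C@@H](C)[C@]24CC[C@]1(CCOC1=O)O4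
F9 | step 16 | 6-ketone | CC(=O)OC[C@]12CCC[C@](C)(C(=O)OC(C)(C)C)[C@H]1C(=O)C[C@@H](C)[C@]24CC[C@]1(CCOC1=O)O4
F10 | step 16 | 6α-alcohol | CC(=O)OC[C@]12CCC[C@](C)(C(=O)OC(C)(C)C)[C@H]1[C@@H](O)C[C@@H](C)[C@]24CC[C@]1(CCOC1=O)O4
F11 | step 16 | 6α-hydroxy acid | CC(=O)OC[C@]12CCC[C@](C)(C(=O)O)[C@H]1[C@@H](O)C[C@@H](C)[C@]24CC[C@]1(CCOC1=O)O4
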